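**Strategy**

Ring C is disconnected across O1–C2 and C3–C4 into a ring A salicylaldehyde (formyl carbon = C4, ortho phenol = O1) and a ring B arylacetylene that supplies C2 and C3. In the key step the C8a phenoxide steers rhodium into the formyl C–H bond, hydroacylation joins C4 to the alkyne terminus C3, and a chiral thiourea then closes O1 onto C2 of the resulting 2'-hydroxychalcone, giving the (2S)-flavanone at its final oxidation level without by-product. The step exploits the ortho relationship of O1 (on C8a) and the C4 carbonyl on ring A. The (R)-lavandulyl chain at C8 comes from an Evans deconjugative prenylation and is attached by directed ortho-metalation.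

Key step: step 11

Assumption: the thiourea, quinidine- or quinine-derived, is used as the pseudoenantiomer favouring addition to the C2 face that gives 2S.

**Route**

Step 1
Reactants: 1 (S)-4-benzyl-1,3-oxazolidin-2-one; 2 3-methylbut-2-enoyl chloride
Product: 3 (4S)-4-benzyl-3-(3-methylbut-2-enoyl)-1,3-oxazolidin-2-one
Conditions: n-BuLi, THF, −78 °C; then 2, −78 → 0 °C
Reagents that add atoms: none
Why: N-acylation of the lithiated Evans oxazolidinone with the acid chloride is a standard imide formation that leaves the conjugated trisubstituted alkene untouched at low temperature.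

Step 2
Reactants: 3 (4S)-4-benzyl-3-(3-methylbut-2-enoyl)-1,3-oxazolidin-2-one; 4 1-bromo-3-methylbut-2-ene (prenyl bromide)
Product: 6 (4S)-4-benzyl-3-[(2S)-5-methyl-2-(prop-1-en-2-yl)hex-4-enoyl]-1,3-oxazolidin-2-one, via sodium dienolate 5 (not isolated)
Conditions: NaN(SiMe3)2, THF, −78 °C; then 4, −78 → −40 °C; AcOH quench
Reagents that add atoms: none
Why: γ-Deprotonation gives the chelated Z(O)-dienolate 5, which is alkylated at the α-carbon (Evans deconjugative asymmetric alkylation) on the face opposite the C4 benzyl group, setting the (2S) stereocenter of the lavandulyl skeleton.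

Step 3
Reactants: 6 (4S)-4-benzyl-3-[(2S)-5-methyl-2-(prop-1-en-2-yl)hex-4-enoyl]-1,3-oxazolidin-2-one
Product: 7 (2S)-5-methyl-2-(prop-1-en-2-yl)hex-4-en-1-ol [(S)-lavandulol]
Conditions: LiBH4, H2O (1 equiv), Et2O, 0 °C
Reagents that add atoms: none
Why: Reductive cleavage of the N-acyloxazolidinone with LiBH4 should deliver the primary alcohol quickly enough to avoid epimerization or reconjugation of the allylic α-stereocenter, and it returns the auxiliary.

Step 4
Reactants: 7 (S)-lavandulol
Product: 8 (2S)-5-methyl-2-(prop-1-en-2-yl)hex-4-en-1-yl trifluoromethanesulfonate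
Conditions: Tf2O, pyridine, CH2Cl2, −78 → −30 °C; cold pentane/silica filtration, used at once
Reagents that add atoms: trifluoromethanesulfonic anhydride, O=S(=O)(OS(=O)(=O)C(F)(F)F)C(F)(F)F
Why: Low-temperature sulfonylation of the primary alcohol does not involve the stereocenter, and immediate use should forestall ionization of the homoallylic triflate.

Step 5
Reactants: 9 5-methoxybenzene-1,3-diol
Product: 10 1-methoxy-3,5-bis(methoxymethoxy)benzene
Conditions: NaH, MOMCl, DMF, 0 °C → rt
Reagents that add atoms: chloromethyl methyl ether (MOMCl), COCCl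
Why: Williamson-type O-alkylation of both phenoxides installs the two acetal directing groups needed for the metalations.

Step 6
Reactants: 10 1-methoxy-3,5-bis(methoxymethoxy)benzene; 8 (S)-lavandulyl triflate
Product: 12 5-methoxy-1,3-bis(methoxymethoxy)-2-[(2R)-5-methyl-2-(prop-1-en-2-yl)hex-4-en-1-yl]benzene, via aryllithium 11 (not isolated)
Conditions: n-BuLi, THF, 0 °C; then 8, −78 → −20 °C
Reagents that add atoms: none
Why: Directed ortho-metalation should occur at the carbon flanked by the two MOM ethers (cooperative chelation), and aryllithium 11 then displaces the primary triflate in an SN2 alkylation that leaves the neighbouring stereocenter untouched (its descriptor changes from S to R only because the aryl-bearing CH2 ranks below isopropenyl).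

Step 7
Reactants: 12 5-methoxy-1,3-bis(methoxymethoxy)-2-[(2R)-lavandulyl]benzene
Product: 14 6-methoxy-2,4-bis(methoxymethoxy)-3-[(2R)-5-methyl-2-(prop-1-en-2-yl)hex-4-en-1-yl]benzaldehyde, via aryllithium 13 (not isolated)
Conditions: n-BuLi, TMEDA, THF, −20 → 0 °C; then DMF, 0 °C → rt; aqueous work-up
Reagents that add atoms: N,N-dimethylformamide, CN(C)C=O
Why: A second directed ortho-metalation at one of the two equivalent positions between OMe and OMOM, followed by DMF quench (Bouveault-type formylation), can give only one regioisomer.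

Step 8
Reactants: 14 6-methoxy-2,4-bis(methoxymethoxy)-3-[(2R)-lavandulyl]benzaldehyde
Product: 15 2-hydroxy-6-methoxy-4-(methoxymethoxy)-3-[(2R)-5-methyl-2-(prop-1-en-2-yl)hex-4-en-1-yl]benzaldehyde
Conditions: HCl (0.2 M in MeOH), 0 °C → rt, stopped at monodeprotection
Reagents that add atoms: none
Why: Mild acid methanolysis should cleave the MOM acetal ortho to the formyl group first, because the carbonyl assists its departure and hydrogen-bonds the liberated phenol, while the para MOM ether and the lavandulyl alkenes react more slowly in cold dilute acid.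

Step 9
Reactants: 16 2-hydroxy-4-methoxybenzaldehyde
Product: 17 4-methoxy-2-(methoxymethoxy)benzaldehyde
Conditions: NaH, MOMCl, DMF, 0 °C → rt
Reagents that add atoms: chloromethyl methyl ether (MOMCl), COCCl
Why: O-alkylation of the sodium phenoxide masks the phenol that would otherwise cyclize onto the alkyne under rhodium catalysis.

Step 10
Reactants: 17 4-methoxy-2-(methoxymethoxy)benzaldehyde
Product: 18 1-ethynyl-4-methoxy-2-(methoxymethoxy)benzene
Conditions: dimethyl (1-diazo-2-oxopropyl)phosphonate, K2CO3, MeOH, rt
Reagents that add atoms: dimethyl (1-diazo-2-oxopropyl)phosphonate, CC(=O)C(=[N+]=[N-])P(=O)(OC)OC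
Why: Seyferth–Gilbert homologation with the Ohira–Bestmann reagent converts the aryl aldehyde into the terminal alkyne under mild carbonate conditions that leave the MOM ether intact.

Step 11
Reactants: 15 2-hydroxy-6-methoxy-4-(methoxymethoxy)-3-[(2R)-lavandulyl]benzaldehyde; 18 1-ethynyl-4-methoxy-2-(methoxymethoxy)benzene
Product: 20 (2S)-5-methoxy-7-(methoxymethoxy)-2-[4-methoxy-2-(methoxymethoxy)phenyl]-8-[(2R)-5-methyl-2-(prop-1-en-2-yl)hex-4-en-1-yl]-2,3-dihydro-4H-chromen-4-one, via chalcone 19 (not isolated)
Conditions: [Rh(cod)Cl]2 (2.5 mol%), Fe(C5H4PPh2)2 (dppf, 5 mol%), Na2CO3 (10 mol%), toluene, 70 °C; then 9-epi-aminoquinidine- or 9-epi-aminoquinine-derived 3,5-bis(trifluoromethyl)phenyl thiourea (15 mol%, the pseudoenantiomer that delivers 2S), −20 °C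
Reagents that add atoms: none
Why: The phenoxide of 15 binds monovalent rhodium, which inserts into the formyl C–H bond; syn-hydrometalation of alkyne 18 with rhodium at the terminal carbon and C–C reductive elimination (chelation-assisted intermolecular alkyne hydroacylation of a salicylaldehyde) form the C3–C4 bond and give (E)-chalcone 19. The bifunctional thiourea then ion-pairs the C8a phenoxide through its quinuclidinium while its two N–H bonds activate the enone carbonyl, and the phenoxide adds to C2 in a 6-endo-trig intramolecular oxa-Michael addition that forms the O1–C2 bond and closes ring C. The closest known reaction type is the tandem rhodium-catalysed alkyne hydroacylation/oxa-Michael synthesis of chroman-4-ones from salicylaldehydes, merged here with the organocatalytic enantioselective cyclization of 2'-hydroxychalcones. The new C2 stereocenter is set under catalyst control, the chiral pocket selecting the enone face that leads to 2S, while the remote lavandulyl center is too far away to bias it. The rhodium stage needs linear regiochemistry and alkyne-over-alkene chemoselectivity, secured by the steric preference for rhodium at the unsubstituted alkyne carbon, by the much faster insertion of alkynes, and by the meta position of the lavandulyl chain, which rules out intramolecular alkene hydroacylation. The closure must stay under kinetic control, secured by the low temperature and by the MOM group on the ring B oxygen, which blocks benzofuran formation from the alkyne and quinone-methide-assisted reopening of the C2–O1 bond; all atoms of 15 and 18 end up in 20 and no by-product is formed.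

Step 12
Reactants: 20 (2S)-bis-MOM flavanone
Product: 21 (2S)-7-hydroxy-2-(2-hydroxy-4-methoxyphenyl)-5-methoxy-8-[(2R)-5-methyl-2-(prop-1-en-2-yl)hex-4-en-1-yl]-2,3-dihydro-4H-chromen-4-one
Conditions: HCl (3 M aqueous), MeOH, 40 °C
Reagents that add atoms: none
Why: Acid-catalysed transacetalization of both phenolic MOM ethers to dimethoxymethane should free the 7- and 2'-hydroxyls under conditions mild enough for the aryl methyl ethers, the lavandulyl alkenes and the C2 stereocenter, which racemizes mainly through base-induced ring opening.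

**Compound list**

1 | (S)-4-benzyl-1,3-oxazolidin-2-one | O=C1N[C@@H](Cc2ccccc2)CO1 | starting material
2 | 3-methylbut-2-enoyl chloride | CC(C)=CC(=O)Cl | starting material
3 | (4S)-4-benzyl-3-(3-methylbut-2-enoyl)-1,3-oxazolidin-2-one | CC(C)=CC(=O)N1[C@@H](Cc2ccccc2)COC1=O | intermediate
4 | 1-bromo-3-methylbut-2-ene (prenyl bromide) | CC(C)=CCBr | starting material
5 | sodium (Z)-dienolate of 3 (O and the isopropenyl carbon cis) | C=C(C)/C=C(\[O-])N1[C@@H](Cc2ccccc2)COC1=O.[Na+] | intermediate
6 | (4S)-4-benzyl-3-[(2S)-5-methyl-2-(prop-1-en-2-yl)hex-4-enoyl]-1,3-oxazolidin-2-one | C=C(C)[C@H](CC=C(C)C)C(=O)N1[C@@H](Cc2ccccc2)COC1=O | intermediate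
7 | (2S)-5-methyl-2-(prop-1-en-2-yl)hex-4-en-1-ol, (S)-lavandulol | C=C(C)[C@H](CC=C(C)C)CO | intermediate
8 | (2S)-5-methyl-2-(prop-1-en-2-yl)hex-4-en-1-yl trifluoromethanesulfonate | C=C(C)[C@H](CC=C(C)C)COS(=O)(=O)C(F)(F)F | intermediate
9 | 5-methoxybenzene-1,3-diol | COc1cc(O)cc(O)c1 | starting material
10 | 1-methoxy-3,5-bis(methoxymethoxy)benzene | COCOc1cc(OC)cc(OCOC)c1 | intermediate
11 | [4-methoxy-2,6-bis(methoxymethoxy)phenyl]lithium | COCOc1cc(OC)cc(OCOC)c1[Li] | intermediate
12 | 5-methoxy-1,3-bis(methoxymethoxy)-2-[(2R)-5-methyl-2-(prop-1-en-2-yl)hex-4-en-1-yl]benzene | C=C(C)[C@H](CC=C(C)C)Cc1c(OCOC)cc(OC)cc1OCOC | intermediate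
13 | {6-methoxy-2,4-bis(methoxymethoxy)-3-[(2R)-5-methyl-2-(prop-1-en-2-yl)hex-4-en-1-yl]phenyl}lithium | C=C(C)[C@H](CC=C(C)C)Cc1c(OCOC)cc(OC)c([Li])c1OCOC | intermediate
14 | 6-methoxy-2,4-bis(methoxymethoxy)-3-[(2R)-5-methyl-2-(prop-1-en-2-yl)hex-4-en-1-yl]benzaldehyde | C=C(C)[C@H](CC=C(C)C)Cc1c(OCOC)cc(OC)c(C=O)c1OCOC | intermediate
15 | 2-hydroxy-6-methoxy-4-(methoxymethoxy)-3-[(2R)-5-methyl-2-(prop-1-en-2-yl)hex-4-en-1-yl]benzaldehyde | C=C(C)[C@H](CC=C(C)C)Cc1c(OCOC)cc(OC)c(C=O)c1O | intermediate
16 | 2-hydroxy-4-methoxybenzaldehyde | O=Cc1ccc(OC)cc1O | starting material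
17 | 4-methoxy-2-(methoxymethoxy)benzaldehyde | O=Cc1ccc(OC)cc1OCOC | intermediate
18 | 1-ethynyl-4-methoxy-2-(methoxymethoxy)benzene | C#Cc1ccc(OC)cc1OCOC | intermediate
19 | (E)-1-{2-hydroxy-6-methoxy-4-(methoxymethoxy)-3-[(2R)-5-methyl-2-(prop-1-en-2-yl)hex-4-en-1-yl]phenyl}-3-[4-methoxy-2-(methoxymethoxy)phenyl]prop-2-en-1-one | C=C(C)[C@H](CC=C(C)C)Cc1c(OCOC)cc(OC)c(C(=O)/C=C/c2ccc(OC)cc2OCOC)c1O | intermediate
20 | (2S)-5-methoxy-7-(methoxymethoxy)-2-[4-methoxy-2-(methoxymethoxy)phenyl]-8-[(2R)-5-methyl-2-(prop-1-en-2-yl)hex-4-en-1-yl]-2,3-dihydro-4H-chromen-4-one | C=C(C)[C@H](CC=C(C)C)Cc1c(OCOC)cc(OC)c2c1O[C@H](c1ccc(OC)cc1OCOC)CC2=O | intermediate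
21 | (2S)-7-hydroxy-2-(2-hydroxy-4-methoxyphenyl)-5-methoxy-8-[(2R)-5-methyl-2-(prop-1-en-2-yl)hex-4-en-1-yl]-2,3-dihydro-4H-chromen-4-one | C=C(C)[C@H](CC=C(C)C)Cc1c(O)cc(OC)c2c1O[C@H](c1ccc(OC)cc1O)CC2=O | target

**Step count and risks**

Total step count: 12. Longest linear sequence: 9 steps (steps 1, 2, 3, 4, 6, 7, 8, 11, 12).

Step 11 is the most likely to fail, through poor facial selectivity in the oxa-Michael closure: the addition is reversible and an uncatalysed background cyclization can erode the kinetic preference. The fallback gives up catalyst control and uses the lavandulyl stereocenter as an internal resolving handle. It sets out from 15 and 18, which are taken by the rhodium stage alone to chalcone 19, and comes back at 20. Chalcone 19 is cyclized under thermodynamic control with an achiral base (CsF, MeCN, rt), which should give 20 together with its C2 epimer, (2R)-5-methoxy-7-(methoxymethoxy)-2-[4-methoxy-2-(methoxymethoxy)phenyl]-8-[(2R)-5-methyl-2-(prop-1-en-2-yl)hex-4-en-1-yl]-2,3-dihydro-4H-chromen-4-one F1. The two are diastereomers and should be separable by preparative HPLC. F1 is returned to the same basic conditions, where it re-equilibrates through 19, and is recycled.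

Step 6 is the second risk, through E2 elimination of the β-branched homoallylic triflate by the hindered, basic aryllithium, or ionization and skeletal rearrangement of the triflate before substitution. The fallback is a Negishi cross-coupling that sets out from 10 and 7 and comes back at 12. Lithiation of 10 as in step 6 and quench with I2 should give 2-iodo-5-methoxy-1,3-bis(methoxymethoxy)benzene F2. Appel iodination of 7 (I2, PPh3, imidazole, CH2Cl2) should give the stable (5S)-6-iodo-2-methyl-5-(prop-1-en-2-yl)hex-2-ene F3. Zinc insertion (Zn dust, LiCl, THF) converts F3 into iodo[(2S)-5-methyl-2-(prop-1-en-2-yl)hex-4-en-1-yl]zinc F4, which is coupled with F2 under Pd(OAc)2/SPhos in THF to give 12. The weakly basic organozinc removes the elimination pathway, and reductive elimination from divalent palladium with this ligand should outrun β-hydride loss.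

Step 8 is the third risk, through poor site selectivity of acetal cleavage, with loss of both MOM groups or of the para one. The fallback replaces selective deprotection by selective protection; it sets out from 14 and comes back at 15. Exhaustive methanolysis (HCl, MeOH, 40 °C) should give 2,4-dihydroxy-6-methoxy-3-[(2R)-5-methyl-2-(prop-1-en-2-yl)hex-4-en-1-yl]benzaldehyde F5. In F5 the 2-hydroxyl is locked in a hydrogen bond to the formyl group, so MOMCl (1 equiv) with K2CO3 in acetone at 0 °C should alkylate only the 4-hydroxyl and give 15.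

Further compounds
F1 | step 11 | (2R)-5-methoxy-7-(methoxymethoxy)-2-[4-methoxy-2-(methoxymethoxy)phenyl]-8-[(2R)-5-methyl-2-(prop-1-en-2-yl)hex-4-en-1-yl]-2,3-dihydro-4H-chromen-4-one | C=C(C)[C@H](CC=C(C)C)Cc1c(OCOC)cc(OC)c2c1O[C@@H](c1ccc(OC)cc1OCOC)CC2=O
F2 | step 6 | 2-iodo-5-methoxy-1,3-bis(methoxymethoxy)benzene | COCOc1cc(OC)cc(OCOC)c1I
F3 | step 6 | (5S)-6-iodo-2-methyl-5-(prop-1-en-2-yl)hex-2-ene, (S)-lavandulyl iodide | C=C(C)[C@H](CC=C(C)C)CI
F4 | step 6 | iodo[(2S)-5-methyl-2-(prop-1-en-2-yl)hex-4-en-1-yl]zinc | C=C(C)[C@H](CC=C(C)C)C[Zn]I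
F5 | step 8 | 2,4-dihydroxy-6-methoxy-3-[(2R)-5-methyl-2-(prop-1-en-2-yl)hex-4-en-1-yl]benzaldehyde | C=C(C)[C@H](CC=C(C)C)Cc1c(O)cc(OC)c(C=O)c1O
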